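Remark: the target has no stereocentre and no stereogenic double bond, so no configuration has to be assigned; compounds 1, 2 and 4 are taken as purchasable.

Compound numbers used in all sections: 1 hexadecanoyl chloride; 2 Meldrum's acid; 3 hexadecanoyl Meldrum's acid; 4 cyclohexane-1,3-dione; 5 hexadecanoylketene; 6 enol ester of 4; 7 tetraketone (C-acyl isomer of 6); 8 2-pentadecyl-7,8-dihydro-4H-chromene-4,5(6H)-dione; 9 target.

## The problem

The target 9 is a 4H-chromen-4-one: a benzene ring (ring A: C4a, C5, C6, C7, C8, C8a) fused to a 4-pyranone (ring B: O1, C2, C3, C4, C4a, C8a), with a hydroxyl on C5 and an unbranched C15 chain on C2. There is no stereocentre, so the problem is one of connectivity and economy. The acyl carbon C4 sits on C4a, between the two oxygen-bearing carbons C5 and C8a. This is a 2-acylresorcinol pattern, which direct electrophilic acylation of a 1,3-dioxygenated benzene does not give, because such rings react para to an oxygen and lead to the 7-hydroxy series. The two oxygens of ring A must end up different, one as O1 of ring B and one as a free hydroxyl, although in any aromatic precursor they are two equivalent phenols that both acylate. The chain is long, waxy and unfunctionalised, so it is best brought in as a fatty acid derivative that supplies C2 together with C1'–C15'; ring B must then close with the chain on C2 and not in a coumarin or exocyclic arrangement. The finished chromone is robust, but the 4-pyranone is opened at C2 by hydroxide or amines and the C1' methylene is vinylogously acidic, so strong bases and nucleophiles are best kept out of the late steps. The feature that makes the key step possible is that ring A carries its oxygens on C5 and C8a, 1,3 to each other, with C4a between them and only hydrogen on C6, C7 and C8. This is the pattern of cyclohexane-1,3-dione 4, whose C2 (the future C4a) is its only nucleophilic carbon, while O1–C2–C3–C4 with the chain are exactly the atoms of the acylketene 5.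

## Retrosynthesis

9 to 8. No skeletal bond is cut. Two hydrogens are returned to C6 and C7 of ring A and the C5 hydroxyl becomes a ketone, which gives 8. The neighbouring choice, opening ring B while ring A is still aromatic, leads back to a 2-acylresorcinol with its two equivalent phenols. Taking ring A out of the aromatic series first inverts its reactivity: C4a changes from the least accessible carbon of a resorcinol into the only nucleophilic carbon of 4. The C5 oxygen then travels as a ketone, so no protecting group is needed and the two ring A oxygens are different from the start. The forward reaction must remove one molecule of hydrogen from ring A alone, sparing the C1' methylene and ring B; aromatisation and the hydrogen bond from the C5 hydroxyl to the C4 carbonyl drive it.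

8 to 3 and 4, through 5, 6 and 7. Two bonds of ring B are cut: C4–C4a and the C–O bond that joins O1 to ring A. This separates the C6 ring 4 from an acyclic C18 piece, the acylketene 5, in which C4 is the ketene carbon, C3 the ketene CH, and C2 with its oxygen the acyl carbonyl. Against the neighbouring cuts:
- A C2–C3 cut (Claisen polarity) would need a polyanion of a methyl ketone on ring A, with ring methylene protons competing.
- A C2–C1' cut would need a C–C coupling of a waxy C14 or C15 electrophile on an acidic bicycle.
- Cutting only at O1 would need an alkynyl acid in place of a fatty acid.

The chosen cut makes the hindered C4–C4a bond and the ring from one reactive intermediate. Both partners are far simpler than the bicyclic product: 4 is symmetric and 5 comes from 3 by heating. The forward reaction must deliver the acyl group to carbon and not leave it on oxygen (6 against 7), and then condense 7 to the pyranone. Compound 7 is in effect a ring-closed polyketide, a fatty acyl starter extended by two acetate units on a ring A that is already closed, so the step also follows the presumed biosynthetic logic.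

3 to 1 and 2. The bond between the acyl carbon and C5 of the dioxanedione ring is cut, giving the C16 acid chloride 1 and Meldrum's acid 2. Compound 3 is chosen as the source of 5 over a preformed β-keto ester because it forms in one operation from the cheapest C16 electrophile and releases 5 below 110 °C. The forward reaction is a C-acylation of a doubly activated methylene.

## Roads not taken

Alternative 1: the route most chemists would draw first. Cut C2–C3 and O1–C2 at the aromatic level. 1-(2,6-Dihydroxyphenyl)ethan-1-one A1 would be acylated on both phenols with 1 to the diester A2. A Baker–Venkataraman rearrangement under strong base, with loss of the second ester, would give the diketone A3, and acid would close ring B to 9. This is short and dependable, but it buys the difficult connectivity (the acyl carbon between two phenols) instead of making it. It also puts in two C16 acyl groups for each one that stays, and it needs a strong-base step on a waxy diester. The chosen plan uses one acyl equivalent, never exposes a phenol before the last step, and creates the C4–C4a bond itself.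

Alternative 2: cut C4–C4a, C3–C4 and O1–C2 so that C4 is a one-carbon unit inserted by carbonylation. A palladium-catalysed carbonylative Sonogashira coupling of 2-iodobenzene-1,3-diol A4 with heptadec-1-yne A5 would give the ynone A6, which would close by 6-endo-dig oxa-Michael addition to 9. Three things speak against it:
- The closure of A6 has a competing 5-exo-dig mode that gives a benzofuranone with an exocyclic alkene.
- Two free ortho phenols crowd the C–I bond and can intercept the acylpalladium intermediate as esters.
- A C17 terminal alkyne is a much less accessible chain source than a C16 acid chloride.

In the chosen plan the ring closure has only one mode and no gas or metal is needed.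

Alternative 3: a ring made from another ring, with ring B masked as an isoxazole. The nitrile oxide from (E)-2,6-dimethoxybenzaldehyde oxime A7 would add to A5 to give the isoxazole A8, whose N–O bond hides the C2–C3–C4 dicarbonyl unit. Reductive N–O cleavage, hydrolysis of the vinylogous amide, cleavage of both methyl ethers and cyclodehydration would then be needed. That is five or more operations, with two methyl ethers introduced only to be removed under strong Lewis acid, and it needs the same costly alkyne. The acylketene delivers the same 1,3-dicarbonyl unit unmasked and already attached to C4a.

Key step: step 2

Step 1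
Reactants: 1 hexadecanoyl chloride; 2 2,2-dimethyl-1,3-dioxane-4,6-dione (Meldrum's acid)
Product: 3 5-(1-hydroxyhexadecylidene)-2,2-dimethyl-1,3-dioxane-4,6-dione
Conditions: pyridine (2.2 equiv), CH2Cl2, 0 °C to rt; wash with dilute aq. HCl; used crude
Reagents that add atoms: none
Why: C-acylation of the doubly activated methylene of Meldrum's acid by an acid chloride with pyridine as base is a standard acylation of an active methylene; the product is held as a hydrogen-bonded enol, which blocks a second acylation, and it is used without heating because it is the thermal source of the acylketene.

Step 2
Reactants: 3 5-(1-hydroxyhexadecylidene)-2,2-dimethyl-1,3-dioxane-4,6-dione; 4 cyclohexane-1,3-dione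
Product: 8 2-pentadecyl-7,8-dihydro-4H-chromene-4,5(6H)-dione, via acylketene 5 (not isolated), via enol ester 6 (not isolated), via tetraketone 7 (not isolated)
Conditions: 4 (1.2 equiv), DMAP (10 mol %), PhMe, 110 °C, slow addition of 3; then TsOH·H2O (30 mol %), Dean–Stark, 110 °C
Reagents that add atoms: none
Why: At 110 °C 3 loses acetone and CO2 to give the acylketene 5, which the enol of 4 first captures at oxygen to give 6; 6 is a vinylogous mixed anhydride that returns to 5 by retro-ene cleavage or hands its acyl group to DMAP, so the mixture should drain to the chelated C-acyl enol 7 (a Steglich-type O-to-C acyl shift, equally describable as a formal [4+2] addition of the 1-oxadiene of 5 across the enol double bond of 4). Acid and removal of water then close ring B by 6-exo-trig attack of an enol oxygen on a carbonyl carbon (side-chain enol oxygen on C8a or ring enol oxygen on C2, both leading to the same product) followed by dehydration, the standard condensation of a 1,3,5-tricarbonyl unit to a 4-pyranone. The closest known reaction types are the annulation of acyl Meldrum's acids with enol ethers to 4-pyranones and with 3-aminocyclohex-2-enones to ring-fused 4-pyridones, the acetoacetylation of cyclic 1,3-diones by diketene, and the DMAP- or cyanide-mediated rearrangement of enol esters to 2-acyl-1,3-diones. No stereocentre is formed. The step needs C- over O-acylation, which is secured by the reversibility of O-acylation and by C2 of 4 being its only nucleophilic carbon; it needs no regiocontrol in the ring closure, because the two carbonyls of 4 are equivalent by symmetry and the one not used becomes C5=O. Slow addition of 3 keeps the concentration of 5 low and so holds back its dimerisation.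

Step 3
Reactants: 8 2-pentadecyl-7,8-dihydro-4H-chromene-4,5(6H)-dione
Product: 9 5-hydroxy-2-pentadecyl-4H-chromen-4-one
Conditions: DDQ (1.3 equiv), TsOH·H2O (10 mol %), 1,4-dioxane, 100 °C
Reagents that add atoms: none
Why: Quinone dehydrogenation of a cyclohexenone ring to a phenol: acid-promoted enolisation of the C5 ketone toward C6, hydride abstraction from C7 by DDQ and loss of a proton should give the C6–C7 dienone, which tautomerises at once (C8–H to the C5 oxygen) to the arene. Aromatisation and the hydrogen bond from the C5 hydroxyl to the C4 carbonyl drive the step, and the chelated, electron-poor phenol should resist further oxidation.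

Compound list
1 | hexadecanoyl chloride | CCCCCCCCCCCCCCCC(=O)Cl | starting material
2 | 2,2-dimethyl-1,3-dioxane-4,6-dione (Meldrum's acid) | CC1(C)OC(=O)CC(=O)O1 | starting material
3 | 5-(1-hydroxyhexadecylidene)-2,2-dimethyl-1,3-dioxane-4,6-dione | CCCCCCCCCCCCCCCC(O)=C1C(=O)OC(C)(C)OC1=O | intermediate
4 | cyclohexane-1,3-dione | O=C1CCCC(=O)C1 | starting material
5 | hexadecanoylketene (3-oxooctadec-1-en-1-one) | CCCCCCCCCCCCCCCC(=O)C=C=O | intermediate (not isolated)
6 | 3-oxocyclohex-1-en-1-yl 3-oxooctadecanoate | CCCCCCCCCCCCCCCC(=O)CC(=O)OC1=CC(=O)CCC1 | intermediate (not isolated)
7 | 3-hydroxy-2-(3-oxooctadecanoyl)cyclohex-2-en-1-one (enol form of 2-(3-oxooctadecanoyl)cyclohexane-1,3-dione) | CCCCCCCCCCCCCCCC(=O)CC(=O)C1=C(O)CCCC1=O | intermediate (not isolated)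
8 | 2-pentadecyl-7,8-dihydro-4H-chromene-4,5(6H)-dione | CCCCCCCCCCCCCCCc1cc(=O)c2c(o1)CCCC2=O | intermediate
9 | 5-hydroxy-2-pentadecyl-4H-chromen-4-one | CCCCCCCCCCCCCCCc1cc(=O)c2c(O)cccc2o1 | target

Total step count: 3. Longest linear sequence: 3 steps (1 to 3 to 8 to 9). No protecting group and no metal is used.

Least certain steps

Step 2 (key step). The acyl transfer may stall at oxygen. The acylketene may also dimerise, or be captured by adventitious water and then decarboxylate, before it reaches carbon. Excess dione may self-condense under the acidic second stage. Fallback: set out from 4, which with pyrrolidine (PhMe, Dean–Stark) would give 3-(pyrrolidin-1-yl)cyclohex-2-en-1-one F1, a vinylogous amide with no O–H that is nucleophilic only at carbon. Heating F1 with 3 in PhMe at 110 °C would give the C-acylated vinylogous amide 2-(3-oxooctadecanoyl)-3-(pyrrolidin-1-yl)cyclohex-2-en-1-one F2. TsOH·H2O (1.1 equiv, PhMe, 80 °C) would then close ring B by addition of the side-chain enol oxygen to the amine-bearing carbon and loss of pyrrolidine. The fallback comes back to the route at 8.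

Step 3. Enolisation toward C6 may be slow, so that hydride transfer is incomplete. Oxidation may also start at the vinylogously activated C1' methylene of the chain, and separation of the waxy product from quinone-derived material may be poor. Fallback: set out from 8 and replace hydride abstraction by halogenation and elimination. CuBr2 (2.2 equiv, EtOAc/CHCl3, reflux) would brominate next to the C5 ketone to give 6-bromo-2-pentadecyl-7,8-dihydro-4H-chromene-4,5(6H)-dione F3 (racemic). Li2CO3 and LiBr in DMF at 120 °C would then remove HBr, and the dienone formed would tautomerise to the phenol. Bromination at either activated methylene of ring A would lead, after loss of HBr, to the same arene. The fallback comes back to the route at 9.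

Step 1. The acyl Meldrum's acid may fragment early (loss of acetone and CO2) or hydrolyse during work-up and storage, and some acylation may occur at oxygen; the crude material then carries impurities into the key step. Fallback: set out from 1 and use a different acylketene source. Claisen acylation of the lithium enolate of tert-butyl acetate (2.1 equiv, from lithium diisopropylamide, THF, −78 °C) with 1 would give tert-butyl 3-oxooctadecanoate F4, which is stable and can be purified. Heating F4 with 4 in xylene at 140 °C, with distillation of tert-butanol, would release the acylketene by retro-ene cleavage. The fallback comes back to the route at 5 and continues as in step 2.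

Further compounds
F1 | step 2 | 3-(pyrrolidin-1-yl)cyclohex-2-en-1-one | O=C1C=C(N2CCCC2)CCC1
F2 | step 2 | 2-(3-oxooctadecanoyl)-3-(pyrrolidin-1-yl)cyclohex-2-en-1-one | CCCCCCCCCCCCCCCC(=O)CC(=O)C1=C(N2CCCC2)CCCC1=O
F3 | step 3 | 6-bromo-2-pentadecyl-7,8-dihydro-4H-chromene-4,5(6H)-dione (racemic) | CCCCCCCCCCCCCCCc1cc(=O)c2c(o1)CCC(Br)C2=O
F4 | step 1 | tert-butyl 3-oxooctadecanoate | CCCCCCCCCCCCCCCC(=O)CC(=O)OC(C)(C)C
A1 | alternative 1 | 1-(2,6-dihydroxyphenyl)ethan-1-one | CC(=O)c1c(O)cccc1O
A2 | alternative 1 | 2-acetyl-1,3-phenylene dihexadecanoate | CCCCCCCCCCCCCCCC(=O)Oc1cccc(OC(=O)CCCCCCCCCCCCCCC)c1C(C)=O
A3 | alternative 1 | 1-(2,6-dihydroxyphenyl)octadecane-1,3-dione | CCCCCCCCCCCCCCCC(=O)CC(=O)c1c(O)cccc1O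
A4 | alternative 2 | 2-iodobenzene-1,3-diol | Oc1cccc(O)c1I
A5 | alternative 2 | heptadec-1-yne | CCCCCCCCCCCCCCCC#C
A6 | alternative 2 | 1-(2,6-dihydroxyphenyl)octadec-2-yn-1-one | CCCCCCCCCCCCCCCC#CC(=O)c1c(O)cccc1O
A7 | alternative 3 | (E)-2,6-dimethoxybenzaldehyde oxime | COc1cccc(OC)c1/C=N/O
A8 | alternative 3 | 3-(2,6-dimethoxyphenyl)-5-pentadecylisoxazole | CCCCCCCCCCCCCCCc1cc(-c2c(OC)cccc2OC)no1
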